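**Retrosynthetic overview**

1. Numbering: C1 is the quaternary carbinol carbon, C2 the CH–OAc carbon, C3 the neighbouring CH–OBz carbon, C4=C5 the alkene, C6 the other CH–OBz carbon and C7 the exocyclic CH2OBz carbon. The route rests on C1 (bearing OH and the C7 oxymethyl arm) lying para to alkene carbon C4 in the six-membered ring, so all seven carbons map onto the achiral 4-hydroxy-4-(silyloxymethyl)cyclohexa-2,5-dienone 5, whose C4 carbonyl is later transposed away.
2. The ester pattern (C2 acetate; C3, C6, C7 benzoates) comes from acylations around a C1/C2 acetonide; the C3–O and C6–O bonds come from a singlet-oxygen [4+2] addition across the C3–C6 diene of 10, anti to the dioxolane, followed by O–O cleavage.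
3. Diene diol 9 comes from Wharton transposition of epoxy ketone 6. Compound 6 comes from tartrate-controlled, hydroxyl-directed nucleophilic epoxidation of one enantiotopic enone arm of 5 (C2–O and C3–O formed; C1, C2, C3 set).
4. Quinol 5 comes from PhI(OAc)2 dearomatisation of phenol 4, made from 4-hydroxybenzyl alcohol 1 and silyl chloride 2.
5. Ring order: the carbocycle is taken from the arene of 1; the oxirane (step 4), the dioxolane (step 6) and the peroxide bridge (step 7) are temporary rings.

Key step: step 4

Assumption: the sense in which the sodium tartrate–peroxide aggregate distinguishes the two enone arms of a para-quinol cannot be predicted; the route is written with L-(+)-diisopropyl tartrate, and D-(−)-diisopropyl tartrate takes its place if the first experiment shows the mirror image of 6.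

**Route**

Step 1
Reactants: 1 4-hydroxybenzyl alcohol; 2 tert-butyldimethylsilyl chloride
Product: 3 tert-butyl{[4-(tert-butyldimethylsilyloxy)phenyl]methoxy}dimethylsilane (bis-silyl ether)
Conditions: TBSCl (2.4 equiv), imidazole, DMF, rt
Reagents that add atoms: tert-butyldimethylsilyl chloride (compound 2), C[Si](C)(Cl)C(C)(C)C
Why: Imidazole-promoted silylation converts both the benzylic and the phenolic hydroxyl, so no selectivity question arises at this stage.

Step 2
Reactants: 3 bis-silyl ether
Product: 4 4-[(tert-butyldimethylsilyloxy)methyl]phenol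
Conditions: K2CO3 (cat.), MeOH, 0 °C to rt
Reagents that add atoms: none
Why: Base-mediated methanolysis cleaves the aryl silyl ether much faster than the alkyl silyl ether because phenoxide is the better leaving group, so only the phenol is released.

Step 3
Reactants: 4 4-[(tert-butyldimethylsilyloxy)methyl]phenol
Product: 5 4-hydroxy-4-[(tert-butyldimethylsilyloxy)methyl]cyclohexa-2,5-dien-1-one (achiral para-quinol)
Conditions: PhI(OAc)2, MeCN/H2O, 0 °C
Reagents that add atoms: water, O
Why: Oxidative dearomatisation of a para-substituted phenol by trivalent iodine, in which water attacks the substituted para carbon of the activated aryloxy-iodane to create the C1 carbinol; the product is achiral because a mirror plane passes through C1, C4 and C7.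

Step 4
Reactants: 5 achiral para-quinol
Product: 6 (1R,5S,6S)-5-hydroxy-5-[(tert-butyldimethylsilyloxy)methyl]-7-oxabicyclo[4.1.0]hept-3-en-2-one (C2,C3-epoxy para-quinol, oxirane cis to the C1 hydroxyl)
Conditions: Ph3COOH (1.1 equiv), NaN(SiMe3)2, L-(+)-diisopropyl tartrate, 4 Å MS, PhMe, −65 to −40 °C; aq NH4Cl
Reagents that add atoms: trityl hydroperoxide, OOC(c1ccccc1)(c1ccccc1)c1ccccc1
Why: Proposed new method: NaN(SiMe3)2 turns the C1 hydroxyl, the hydroperoxide and the tartrate into one sodium alkoxide/peroxide aggregate, from which the trityl peroxide anion adds in a Weitz–Scheffer conjugate addition to C2, the enone β-carbon next to the anchoring C1 alkoxide, and the resulting C3–C4 enolate then displaces trityl oxide at the proximal peroxide oxygen, closing the oxirane in a 3-exo-tet mode. The closest known reactions are the tartrate-mediated, hydroxyl-directed nucleophilic epoxidation of quinone monoketals and the achiral syn-epoxidation of para-quinols directed by the tertiary hydroxyl; what is new is that the chiral aggregate has to choose between the two enantiotopic enone arms of a para-quinol. C2 and C3 are fixed relative to C1 by delivery of the peroxide from the alkoxide-bound face (syn), and the absolute configuration of all three centres follows from which arm the tartrate complex selects, since that choice makes C1 stereogenic. The step needs enantiotopic-group selectivity, face selectivity and mono-epoxidation: the single alkoxide anchor at C1 ties the reagent to one face and within reach of C2 and C6 only, the tartrate has to break the symmetry between these two carbons, and the peroxide is kept near one equivalent. Any second, again hydroxyl-directed epoxidation should consume the minor enantiomer faster, because its remaining enone arm is the one the chiral complex prefers, so over-oxidation would raise the enantiomeric purity of 6 at the cost of yield.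

Step 5
Reactants: 6 epoxy para-quinol
Product: 9 (1S,2S)-1-[(tert-butyldimethylsilyloxy)methyl]cyclohexa-3,5-diene-1,2-diol (cis-diol), via epoxy hydrazone 7 (not isolated), via alkenyl diazene 8 (not isolated)
Conditions: N2H4·H2O, AcOH (cat.), MeOH, 0 °C to rt
Reagents that add atoms: none
Why: Wharton transposition: hydrazone 7 opens the oxirane at C3–O to alkenyl diazene 8, which loses N2 and takes up hydrogen at C4, so C3=C4 forms while the untouched C2–O bond stays cis to C1–OH; conjugate addition of hydrazine to the other enone is slowed because its β-carbon C6 adjoins the fully substituted C1.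

Step 6
Reactants: 9 cis-diene diol
Product: 10 (3aS,7aS)-3a-[(tert-butyldimethylsilyloxy)methyl]-2,2-dimethyl-3a,7a-dihydro-1,3-benzodioxole (C1/C2 acetonide of 9)
Conditions: Me2C(OMe)2, PPTS (cat.), acetone, rt
Reagents that add atoms: 2,2-dimethoxypropane, COC(C)(C)OC
Why: Acid-catalysed transketalisation closes a cis-fused dioxolane on the cis C1/C2 diol, which blocks dehydrative aromatisation of the dihydroarene diol and provides the facial bias for the next step; no stereocentre is touched.

Step 7
Reactants: 10 diene acetonide
Product: 12 (1R,2S,3R,6S)-1-[(tert-butyldimethylsilyloxy)methyl]-1,2-O-isopropylidenecyclohex-4-ene-1,2,3,6-tetrol (C3 and C6 hydroxyls cis to each other and trans to the dioxolane), via endoperoxide 11 (not isolated)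
Conditions: O2, hν (visible), tetraphenylporphyrin (cat.), CH2Cl2, −78 °C; then thiourea, MeOH, −78 °C to rt
Reagents that add atoms: dioxygen, O=O
Why: Singlet oxygen adds as a dienophile in a [4+2] cycloaddition across C3 and C6 of the s-cis diene on the face opposite the dioxolane oxygens (the C7 arm on that face is expected to lie pseudo-equatorial), which sets C3 and C6 cis to each other and trans to the C1/C2 oxygens; thiourea then cleaves only the O–O bond with retention at both carbons.

Step 8
Reactants: 12 silyl-protected diol
Product: 13 (1R,2S,3R,6S)-1-(hydroxymethyl)-1,2-O-isopropylidenecyclohex-4-ene-1,2,3,6-tetrol (C3, C6 and C7 hydroxyls free)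
Conditions: Bu4NF, AcOH, THF, 0 °C to rt
Reagents that add atoms: none
Why: Fluoride cleaves the primary silyl ether under acetic acid buffering, and the acetonide and the allylic alcohols are left alone because no ester is yet present to migrate.

Step 9
Reactants: 13 triol acetonide
Product: 14 (1R,2S,3R,6S)-3,6-bis(benzoyloxy)-1-[(benzoyloxy)methyl]-1,2-O-isopropylidenecyclohex-4-ene-1,2-diol (tribenzoate acetonide)
Conditions: BzCl (excess), pyridine, DMAP (cat.), CH2Cl2, 0 °C to rt
Reagents that add atoms: benzoyl chloride, O=C(Cl)c1ccccc1
Why: DMAP-catalysed acylation with excess benzoyl chloride esterifies the two secondary allylic hydroxyls and the neopentyl-type primary hydroxyl in one operation, while the C1 and C2 oxygens stay locked in the acetonide.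

Step 10
Reactants: 14 tribenzoate acetonide
Product: 15 (1S,2S,3R,6S)-3,6-bis(benzoyloxy)-1-[(benzoyloxy)methyl]cyclohex-4-ene-1,2-diol (C1 and C2 hydroxyls free)
Conditions: TFA/H2O (9:1), 0 °C to rt
Reagents that add atoms: none
Why: Aqueous acid hydrolyses the isopropylidene acetal through the oxocarbenium ion at the acetal carbon, so no ring C–O bond is broken, and the benzoates, which migrate only slowly under acid, stay in place.

Step 11
Reactants: 15 diol tribenzoate
Product: 16 (1R,2S,3R,6S)-2-acetoxy-3,6-bis(benzoyloxy)-1-[(benzoyloxy)methyl]cyclohex-4-en-1-ol (target)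
Conditions: Ac2O (1.5 equiv), pyridine, DMAP (cat.), CH2Cl2, 0 °C
Reagents that add atoms: acetic anhydride, CC(=O)OC(C)=O
Why: DMAP-catalysed acetylation takes the secondary C2 hydroxyl and leaves the tertiary C1 hydroxyl, flanked by three substituted carbons, free; this gives the target with C1 and C2 as set in step 4 and C3 and C6 as set in step 7.

**Compound list**

1 | 4-hydroxybenzyl alcohol | OCc1ccc(O)cc1 | starting material
2 | tert-butyldimethylsilyl chloride | C[Si](C)(Cl)C(C)(C)C | starting material
3 | tert-butyl{[4-(tert-butyldimethylsilyloxy)phenyl]methoxy}dimethylsilane | CC(C)(C)[Si](C)(C)OCc1ccc(O[Si](C)(C)C(C)(C)C)cc1 | intermediate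
4 | 4-[(tert-butyldimethylsilyloxy)methyl]phenol | CC(C)(C)[Si](C)(C)OCc1ccc(O)cc1 | intermediate
5 | 4-hydroxy-4-[(tert-butyldimethylsilyloxy)methyl]cyclohexa-2,5-dien-1-one | O=C1C=CC(O)(CO[Si](C)(C)C(C)(C)C)C=C1 | intermediate
6 | (1R,5S,6S)-5-hydroxy-5-[(tert-butyldimethylsilyloxy)methyl]-7-oxabicyclo[4.1.0]hept-3-en-2-one | O=C1C=C[C@](O)(CO[Si](C)(C)C(C)(C)C)[C@H]2O[C@@H]12 | intermediate
7 | hydrazone of 6 at C4 (not isolated) | NN=C1C=C[C@](O)(CO[Si](C)(C)C(C)(C)C)[C@H]2O[C@@H]12 | intermediate
8 | C4 alkenyl diazene with C3=C4 and C5=C6, cis C1/C2 diol (not isolated) | N=NC1=C[C@H](O)[C@@](O)(CO[Si](C)(C)C(C)(C)C)C=C1 | intermediate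
9 | (1S,2S)-1-[(tert-butyldimethylsilyloxy)methyl]cyclohexa-3,5-diene-1,2-diol | O[C@H]1C=CC=C[C@]1(O)CO[Si](C)(C)C(C)(C)C | intermediate
10 | (3aS,7aS)-3a-[(tert-butyldimethylsilyloxy)methyl]-2,2-dimethyl-3a,7a-dihydro-1,3-benzodioxole | CC1(C)O[C@H]2C=CC=C[C@@]2(CO[Si](C)(C)C(C)(C)C)O1 | intermediate
11 | endoperoxide of 10, peroxide bridge from C3 to C6 on the face opposite the dioxolane (not isolated) | CC1(C)O[C@H]2[C@H]3C=C[C@H](OO3)[C@@]2(CO[Si](C)(C)C(C)(C)C)O1 | intermediate
12 | (1R,2S,3R,6S)-1-[(tert-butyldimethylsilyloxy)methyl]-1,2-O-isopropylidenecyclohex-4-ene-1,2,3,6-tetrol | CC1(C)O[C@H]2[C@H](O)C=C[C@H](O)[C@@]2(CO[Si](C)(C)C(C)(C)C)O1 | intermediate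
13 | (1R,2S,3R,6S)-1-(hydroxymethyl)-1,2-O-isopropylidenecyclohex-4-ene-1,2,3,6-tetrol | CC1(C)O[C@H]2[C@H](O)C=C[C@H](O)[C@@]2(CO)O1 | intermediate
14 | (1R,2S,3R,6S)-3,6-bis(benzoyloxy)-1-[(benzoyloxy)methyl]-1,2-O-isopropylidenecyclohex-4-ene-1,2-diol | CC1(C)O[C@H]2[C@H](OC(=O)c3ccccc3)C=C[C@H](OC(=O)c3ccccc3)[C@@]2(COC(=O)c3ccccc3)O1 | intermediate
15 | (1S,2S,3R,6S)-3,6-bis(benzoyloxy)-1-[(benzoyloxy)methyl]cyclohex-4-ene-1,2-diol | O[C@H]1[C@H](OC(=O)c2ccccc2)C=C[C@H](OC(=O)c2ccccc2)[C@]1(O)COC(=O)c1ccccc1 | intermediate
16 | (1R,2S,3R,6S)-2-acetoxy-3,6-bis(benzoyloxy)-1-[(benzoyloxy)methyl]cyclohex-4-en-1-ol | CC(=O)O[C@H]1[C@H](OC(=O)c2ccccc2)C=C[C@H](OC(=O)c2ccccc2)[C@]1(O)COC(=O)c1ccccc1 | target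

**Step count and risk**

Total step count: 11. Longest linear sequence: 11 steps (from 1 to 16).

Steps most likely to fail:

1. Step 4 (proposed new method). The tartrate aggregate may discriminate poorly between the two enone arms, giving low enantiomeric purity, or a second directed epoxidation may outpace the first. The fallback uses known chemistry, sets out from 5 and comes back at 9, at the cost of half the material.
   - Hydroxyl-directed syn-epoxidation without chiral additive (tBuOOH, DBU, CH2Cl2, 0 °C) should give 6 together with its mirror image, the enantiomeric epoxy quinol F1.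
   - Wharton transposition as in step 5 carries the racemate on, the mirror-image series passing through the enantiomeric hydrazone F2 and the enantiomeric alkenyl diazene F3, to 9 mixed with the enantiomeric diene diol F4.
   - Lipase-catalysed acylation (Burkholderia cepacia lipase, vinyl acetate, tBuOMe, rt) then resolves the pair. By the empirical size rule for secondary alcohols (C1 large, vinylic C3 medium) it is expected to acetylate the (2R) enantiomer to the enantiomeric diol 2-acetate F5 and to leave 9, which is separated by chromatography.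

2. Step 5. Hydrazine may add in conjugate fashion to the remaining enone and close a pyrazoline, or the diene diol may dehydrate to a phenol under the reaction conditions. The fallback avoids hydrazine, sets out from 6 and comes back at 9.
   - Luche reduction (NaBH4, CeCl3·7H2O, MeOH, −78 °C) should give the epoxy allylic alcohol F6 as C4 epimers, whose configuration is of no consequence.
   - Mesylation of the secondary hydroxyl (MsCl, Et3N, CH2Cl2, −20 °C) gives the epoxy mesylate F7.
   - NaI and zinc dust in DMF convert it in the flask into the allylic iodide F8, which undergoes reductive elimination with opening of the oxirane at C3–O, the known transposition of 2,3-epoxy halides to allylic alcohols, to give 9.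

3. Step 7. Facial selectivity may be poor because the C7 silyloxymethyl arm sits on the face that oxygen must approach, or ene-type hydroperoxidation may compete. The fallback builds the two C–O bonds one after the other, sets out from 10 and comes back at 12.
   - mCPBA (NaHCO3, CH2Cl2, 0 °C) should epoxidise the less hindered C3=C4 alkene anti to the dioxolane to give the vinyl epoxide F9.
   - Pd(PPh3)4 (zerovalent palladium) with AcOH in THF ionises the allylic C4–O bond with inversion, and acetate attacks C6 anti to palladium, giving the cis-1,4-hydroxy acetate F10 with C3–OH and C6–OAc both trans to the dioxolane.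
   - K2CO3 in MeOH removes the acetate to give 12.

Further compounds
F1 | step 4 | enantiomer of 6, (1S,5R,6R)-5-hydroxy-5-[(tert-butyldimethylsilyloxy)methyl]-7-oxabicyclo[4.1.0]hept-3-en-2-one | O=C1C=C[C@@](O)(CO[Si](C)(C)C(C)(C)C)[C@@H]2O[C@H]12
F2 | step 4 | enantiomer of hydrazone 7 | NN=C1C=C[C@@](O)(CO[Si](C)(C)C(C)(C)C)[C@@H]2O[C@H]12
F3 | step 4 | enantiomer of alkenyl diazene 8 | N=NC1=C[C@@H](O)[C@](O)(CO[Si](C)(C)C(C)(C)C)C=C1
F4 | step 4 | enantiomer of 9, (1R,2R)-1-[(tert-butyldimethylsilyloxy)methyl]cyclohexa-3,5-diene-1,2-diol | O[C@@H]1C=CC=C[C@@]1(O)CO[Si](C)(C)C(C)(C)C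
F5 | step 4 | (1R,2R)-2-acetoxy-1-[(tert-butyldimethylsilyloxy)methyl]cyclohexa-3,5-dien-1-ol | CC(=O)O[C@@H]1C=CC=C[C@@]1(O)CO[Si](C)(C)C(C)(C)C
F6 | step 5 | C4 alcohol from 6 (2,3-epoxy-cyclohex-5-ene-1,4-diol with C7 silyl ether, C4 epimers) | OC1C=C[C@](O)(CO[Si](C)(C)C(C)(C)C)[C@H]2O[C@@H]12
F7 | step 5 | C4 mesylate of F6 | CS(=O)(=O)OC1C=C[C@](O)(CO[Si](C)(C)C(C)(C)C)[C@H]2O[C@@H]12
F8 | step 5 | C4 iodide from F7 (formed in the flask) | IC1C=C[C@](O)(CO[Si](C)(C)C(C)(C)C)[C@H]2O[C@@H]12
F9 | step 7 | C3,C4-epoxide of 10, oxirane trans to the dioxolane | CC1(C)O[C@H]2[C@@H]3O[C@@H]3C=C[C@@]2(CO[Si](C)(C)C(C)(C)C)O1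
F10 | step 7 | 6-O-acetate of 12 (C3 hydroxyl free) | CC1(C)O[C@H]2[C@H](O)C=C[C@H](OC(C)=O)[C@@]2(CO[Si](C)(C)C(C)(C)C)O1
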